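J appeared in Tuesday's and Monday's runs at a steady share of the L spent, so I ranked what those runs showed, from what showed first to what showed last.

| flask | L | remark | time |
|---|---|---|---|
| Tuesday's | 0.15 M | run made earlier |  |
| Monday's | 0.84 M | run made earlier |  |
| amber | 1.0 M |  | 6.0 min |
| violet | 0.24 M |  | 20 min |

- Tuesday's (time / min: J / %, L / %): 3.00: 8.2, 81.4; 6.00: 13.9, 67.0; 8.00: 17.0, 59.1; 12.0: 22.9, 47.4; 15.0: 27.7, 39.5; 20.0: 31.0, 29.6
- Monday's (time / min: J / %, L / %): 1.00: 2.1, 93.7; 3.00: 7.6, 81.2; 6.00: 14.0, 66.7; 8.00: 18.0, 58.4; 12.0: 21.7, 45.3; 15.0: 26.8, 37.3; 20.0: 31.5, 27.2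

(standard deviation of a reading: 0.5 percentage points)



- which of the two ends with the higher amount of J, in percent of the L charged ("neither" if they lie within 2 percentage points) (amber / violet / neither)
- J at the end, in percent of the L charged, amber
- J at the end, in percent of the L charged, violet

The first rung was the split between J and whatever else L became, its selectivity: the J share of spent L was 0.441 in Tuesday's run at 3.00 min and 0.433 in Monday's run at 20.0 min. So the split already stood at the first firm reading. The next rung was the loss of L. Tuesday's run kept 67.0% at 6.00 min, which gave a turnover time, the time in which [L] falls by a factor of e, of 15.0 min. Monday's run, charged 5.60 times higher, kept 66.7% at that time, so L looked first order and I counted time in turnovers. The last rung was a drift: at 20.0 min, L stood at 29.6% in Tuesday's run and 27.2% in Monday's, a gap of 2.4 percentage points against a scatter of 0.5 points, yet J read 31.0% and 31.5%.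

I reckoned J as the selectivity times the spent fraction, which is one minus e to the minus turnovers. Amber stopped at 0.400 turnovers and violet at 1.33, which gave me 14.3% for amber and 31.9% for violet. The forecast named violet, with 14.1% for amber and 31.2% for violet, both lower than mine, and said violet ends higher “simply because it runs longer”.

    L ⇌ D (K = 1.80, k = 6.72 × 10⁻⁴ s⁻¹)
    D ⇌ Z (K = 40.0, k = 5.96 × 10⁻⁴ s⁻¹)
    L → J (k = 4.64 × 10⁻⁴ s⁻¹)
    Z → G (k = 2.37 × 10⁻⁴ s⁻¹)
    G ⇌ X (K = 0.600, k = 1.59 × 10⁻⁴ s⁻¹)
    L + Z → E (k = 0.00465 L mol⁻¹ s⁻¹)
    X → Q (k = 3.17 × 10⁻⁵ s⁻¹)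

The flask gave amber 13.7% and violet 31.4%. Amber's short time was part of the reason: amber given violet's time reached 30.8% instead of 13.7%, and left ten times as long it reached 41.8%, while the difference in [L] was not the reason, since amber with violet's charge stayed at 13.8%. With the turnover time of 15.0 min, amber had stopped at 0.400 turnovers and violet at 1.33. The flask amber left until 25 min stood at 1.67 turnovers, where the same count gave 35.1%, and its J was 33.9%.

All runs are simulated on assumed constants; scatter was added.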